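Everything rests on cutting the bond between C2 (the aryl-bearing carbon of the 1,1-disubstituted alkene) and C3 (the angelate-bearing carbinol stereocentre) of the hepta-1,5-diene chain. The key step is a lithiation–borylation: the sparteine-complexed α-lithiated carbamate of homoprenyl alcohol adds to a 1-arylvinyl pinacol boronate that already carries the fully substituted benzene ring; stereospecific 1,2-migration of the arylvinyl group from boron to carbon forms C2–C3 and fixes C3, and C–B oxidation in the same flask returns the oxygen. The step exploits the C3–O bond (directing group, then leaving group, then restored as the ester site) and the sp2 nature of C2. Angeloylation, desilylation and hindrance-controlled acetylation finish the route.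

Key step: step 8

Remark: the sense of deprotonation is assigned from the established preference of s-BuLi/(−)-sparteine for the pro-S proton of O-alkyl carbamates, so the mirror-image ligand (+)-sparteine is specified. Ring positions carry primes (C1' bears the side chain); chain atoms are numbered as in hepta-1,5-diene.

Step 1
Reactants: 1 2,3-dimethoxytoluene
Product: 4 1-(2,3-dimethoxy-4-methylphenyl)ethanone, via aryllithium 2 (not isolated), via lithium hemiaminal adduct 3 (not isolated)
Conditions: n-BuLi, TMEDA, Et2O, 0 °C → rt; then MeC(O)N(OMe)Me, −78 °C → rt; aq NH4Cl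
Reagents that add atoms: N-methoxy-N-methylacetamide, CC(=O)N(C)OC
Why: Directed ortho-metalation: the only ring C–H ortho to a methoxy group (para to the methyl) is lithiated, and the Weinreb amide stops at the ketone through its chelated tetrahedral adduct.

Step 2
Reactants: 4 1-(2,3-dimethoxy-4-methylphenyl)ethanone
Product: 6 1-(2-hydroxy-3-methoxy-4-methylphenyl)ethanone, via aryloxydichloroborane chelate 5 (not isolated)
Conditions: BCl3, CH2Cl2, −78 → 0 °C; then H2O
Reagents that add atoms: none
Why: Chelation-controlled Lewis-acid ether cleavage: only the methoxy group ortho to the acetyl carbonyl can form the six-membered boron chelate, so only it should be demethylated.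

Step 3
Reactants: 6 1-(2-hydroxy-3-methoxy-4-methylphenyl)ethanone
Product: 8 1-(2,5-dihydroxy-3-methoxy-4-methylphenyl)ethanone, via potassium aryl sulfate 7 (not isolated)
Conditions: K2S2O8, aq KOH, 0 → 20 °C; then aq HCl, Na2SO3, 90 °C
Reagents that add atoms: potassium peroxydisulfate, [K+].[K+].[O-]S(=O)(=O)OOS(=O)(=O)[O-]
Why: Elbs persulfate oxidation: the phenoxide is attacked by peroxydisulfate at its free para carbon (C5'), and acid hydrolysis of the aryl sulfate releases the hydroquinone.

Step 4
Reactants: 8 1-(2,5-dihydroxy-3-methoxy-4-methylphenyl)ethanone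
Product: 9 1-[3-methoxy-4-methyl-2,5-bis(triisopropylsilyloxy)phenyl]ethanone
Conditions: TIPSOTf, 2,6-lutidine, CH2Cl2, 0 °C → rt; dilute HCl wash
Reagents that add atoms: triisopropylsilyl trifluoromethanesulfonate, CC(C)[Si](C(C)C)(C(C)C)OS(=O)(=O)C(F)(F)F
Why: O-silylation with the silyl triflate is reactive enough to cap the hydrogen-bonded C2' hydroxyl as well, and aryl TIPS ethers should withstand the organolithium and alkaline peroxide of step 8 (the acid wash returns any silyl enol ether to the ketone).

Step 5
Reactants: 9 1-[3-methoxy-4-methyl-2,5-bis(triisopropylsilyloxy)phenyl]ethanone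
Product: 10 1-[3-methoxy-4-methyl-2,5-bis(triisopropylsilyloxy)phenyl]ethenyl trifluoromethanesulfonate
Conditions: Tf2O, 2,6-di-tert-butyl-4-methylpyridine, CH2Cl2, 0 °C → rt
Reagents that add atoms: trifluoromethanesulfonic anhydride, O=S(=O)(OS(=O)(=O)C(F)(F)F)C(F)(F)F
Why: Enol triflate formation by O-sulfonylation of the ketone and loss of a methyl proton to the hindered base, which avoids an enolate that could take over the ortho silyl group.

Step 6
Reactants: 10 1-[3-methoxy-4-methyl-2,5-bis(triisopropylsilyloxy)phenyl]ethenyl trifluoromethanesulfonate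
Product: 11 2-{1-[3-methoxy-4-methyl-2,5-bis(triisopropylsilyloxy)phenyl]ethenyl}-4,4,5,5-tetramethyl-1,3,2-dioxaborolane
Conditions: B2pin2, PdCl2(PPh3)2, PPh3, KOPh, toluene, 50 °C
Reagents that add atoms: bis(pinacolato)diboron, CC1(C)OB(B2OC(C)(C)C(C)(C)O2)OC1(C)C
Why: Miyaura borylation of an alkenyl triflate (oxidative addition, phenoxide-assisted transmetalation, reductive elimination) gives the 1-arylvinyl boronate without organolithium chemistry next to the silyl ethers.

Step 7
Reactants: 12 4-methylpent-3-en-1-ol
Product: 13 4-methylpent-3-en-1-yl N,N-diisopropylcarbamate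
Conditions: iPr2NCOCl, Et3N, CH2Cl2, reflux
Reagents that add atoms: N,N-diisopropylcarbamoyl chloride, CC(C)N(C(C)C)C(Cl)=O
Why: Carbamoylation of the primary alcohol gives the Hoppe carbamate that both directs α-lithiation and later serves as the leaving group.

Step 8
Reactants: 13 4-methylpent-3-en-1-yl N,N-diisopropylcarbamate; 11 2-{1-[3-methoxy-4-methyl-2,5-bis(triisopropylsilyloxy)phenyl]ethenyl}-4,4,5,5-tetramethyl-1,3,2-dioxaborolane
Product: 17 (S)-2-[3-methoxy-4-methyl-2,5-bis(triisopropylsilyloxy)phenyl]-6-methylhepta-1,5-dien-3-ol, via lithiated carbamate 14 (not isolated), via boronate complex 15 (not isolated), via allylic boronic ester 16 (not isolated)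
Conditions: 13, s-BuLi, (+)-sparteine, Et2O, −78 °C; then 11, −78 °C; MgBr2·OEt2, −78 °C → reflux; then 30% H2O2, aq NaOH, THF, 0 °C → rt
Reagents that add atoms: hydrogen peroxide, OO
Why: s-BuLi/(+)-sparteine should remove the pro-R O–CH2 proton of 13 to give the configurationally stable (R)-lithiated carbamate 14, which is borylated by 11 with retention to give boronate complex 15; on warming with MgBr2 the 1-arylvinyl group migrates from boron to carbon anti-periplanar to the departing carbamate (inversion), forming the C2–C3 bond in 16, and alkaline H2O2 turns C–B into C–O with retention. The closest known reaction type is the Hoppe–Matteson–Aggarwal lithiation–borylation of primary O-alkyl carbamates with alkenyl pinacol boronates followed by oxidation. No ring is closed. The single stereocentre C3 is controlled by the chiral diamine in the deprotonation and relayed stereospecifically (retention, inversion, retention), which should deliver the (S) carbinol. The step needs lithiation at O–CH2 rather than at the allylic CH2, secured by the carbamate carbonyl that binds the base; migration of carbon rather than pinacol oxygen, secured by the high migratory aptitude of the sp2 carbon; and configurational integrity of the secondary allylic boronate, secured by the pinacol ester, which resists 1,3-borotropic shift before oxidation.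

Step 9
Reactants: 17 (S)-2-[3-methoxy-4-methyl-2,5-bis(triisopropylsilyloxy)phenyl]-6-methylhepta-1,5-dien-3-ol
Product: 18 (S)-2-[3-methoxy-4-methyl-2,5-bis(triisopropylsilyloxy)phenyl]-6-methylhepta-1,5-dien-3-yl (Z)-2-methylbut-2-enoate
Conditions: angelic acid, 2,4,6-trichlorobenzoyl chloride, Et3N, toluene, rt; then 17, 75 °C
Reagents that add atoms: angelic acid, C/C=C(/C)C(=O)O
Why: Yamaguchi esterification through the mixed 2,4,6-trichlorobenzoic anhydride acylates the hindered secondary allylic alcohol without nucleophilic catalyst, which should avoid Z→E isomerisation to the tiglate and leaves C3 untouched.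

Step 10
Reactants: 18 (S)-2-[3-methoxy-4-methyl-2,5-bis(triisopropylsilyloxy)phenyl]-6-methylhepta-1,5-dien-3-yl (Z)-2-methylbut-2-enoate
Product: 19 (S)-2-(2,5-dihydroxy-3-methoxy-4-methylphenyl)-6-methylhepta-1,5-dien-3-yl (Z)-2-methylbut-2-enoate
Conditions: TBAF, AcOH, THF, 0 °C → rt, argon
Reagents that add atoms: none
Why: Fluoride-mediated cleavage of both aryl silyl ethers, buffered by acetic acid so that phenoxide-induced acyl transfer and air oxidation of the hydroquinone should be suppressed.

Step 11
Reactants: 19 (S)-2-(2,5-dihydroxy-3-methoxy-4-methylphenyl)-6-methylhepta-1,5-dien-3-yl (Z)-2-methylbut-2-enoate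
Product: 20 (S)-2-(5-acetoxy-2-hydroxy-3-methoxy-4-methylphenyl)-6-methylhepta-1,5-dien-3-yl (Z)-2-methylbut-2-enoate
Conditions: Ac2O (1.05 equiv), pyridine, CH2Cl2, −20 → 0 °C
Reagents that add atoms: acetic anhydride, CC(=O)OC(C)=O
Why: Kinetically site-selective O-acetylation: the C5' hydroxyl (flanked by CH3 and H) should react much faster than the C2' hydroxyl, which is flanked by OMe and the branched alkenyl group and hydrogen-bonded to the methoxy oxygen.

Compound list
1 | 2,3-dimethoxytoluene | COc1cccc(C)c1OC | starting material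
2 | (2,3-dimethoxy-4-methylphenyl)lithium | [Li]c1ccc(C)c(OC)c1OC | intermediate
3 | lithium 1-(2,3-dimethoxy-4-methylphenyl)-1-[methoxy(methyl)amino]ethanolate | CC(O[Li])(N(C)OC)c1ccc(C)c(OC)c1OC | intermediate
4 | 1-(2,3-dimethoxy-4-methylphenyl)ethanone | CC(=O)c1ccc(C)c(OC)c1OC | intermediate
5 | (2-acetyl-6-methoxy-5-methylphenoxy)dichloroborane | CC(=O)c1ccc(C)c(OC)c1OB(Cl)Cl | intermediate
6 | 1-(2-hydroxy-3-methoxy-4-methylphenyl)ethanone | CC(=O)c1ccc(C)c(OC)c1O | intermediate
7 | potassium 5-acetyl-4-hydroxy-3-methoxy-2-methylphenyl sulfate | CC(=O)c1cc(OS(=O)(=O)[O-])c(C)c(OC)c1O.[K+] | intermediate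
8 | 1-(2,5-dihydroxy-3-methoxy-4-methylphenyl)ethanone | CC(=O)c1cc(O)c(C)c(OC)c1O | intermediate
9 | 1-[3-methoxy-4-methyl-2,5-bis(triisopropylsilyloxy)phenyl]ethanone | CC(=O)c1cc(O[Si](C(C)C)(C(C)C)C(C)C)c(C)c(OC)c1O[Si](C(C)C)(C(C)C)C(C)C | intermediate
10 | 1-[3-methoxy-4-methyl-2,5-bis(triisopropylsilyloxy)phenyl]ethenyl trifluoromethanesulfonate | C=C(OS(=O)(=O)C(F)(F)F)c1cc(O[Si](C(C)C)(C(C)C)C(C)C)c(C)c(OC)c1O[Si](C(C)C)(C(C)C)C(C)C | intermediate
11 | 2-{1-[3-methoxy-4-methyl-2,5-bis(triisopropylsilyloxy)phenyl]ethenyl}-4,4,5,5-tetramethyl-1,3,2-dioxaborolane | C=C(B1OC(C)(C)C(C)(C)O1)c1cc(O[Si](C(C)C)(C(C)C)C(C)C)c(C)c(OC)c1O[Si](C(C)C)(C(C)C)C(C)C | intermediate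
12 | 4-methylpent-3-en-1-ol | CC(C)=CCCO | starting material
13 | 4-methylpent-3-en-1-yl N,N-diisopropylcarbamate | CC(C)=CCCOC(=O)N(C(C)C)C(C)C | intermediate
14 | (R)-1-lithio-4-methylpent-3-en-1-yl N,N-diisopropylcarbamate ((+)-sparteine complex) | [Li][C@H](CC=C(C)C)OC(=O)N(C(C)C)C(C)C | intermediate
15 | lithium boronate complex of 11 with the (R)-carbenoid carbon of 14 | C=C(c1cc(O[Si](C(C)C)(C(C)C)C(C)C)c(C)c(OC)c1O[Si](C(C)C)(C(C)C)C(C)C)[B-]1(OC(C)(C)C(C)(C)O1)[C@H](CC=C(C)C)OC(=O)N(C(C)C)C(C)C.[Li+] | intermediate
16 | 2-{(S)-2-[3-methoxy-4-methyl-2,5-bis(triisopropylsilyloxy)phenyl]-6-methylhepta-1,5-dien-3-yl}-4,4,5,5-tetramethyl-1,3,2-dioxaborolane | C=C(c1cc(O[Si](C(C)C)(C(C)C)C(C)C)c(C)c(OC)c1O[Si](C(C)C)(C(C)C)C(C)C)[C@H](CC=C(C)C)B1OC(C)(C)C(C)(C)O1 | intermediate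
17 | (S)-2-[3-methoxy-4-methyl-2,5-bis(triisopropylsilyloxy)phenyl]-6-methylhepta-1,5-dien-3-ol | C=C(c1cc(O[Si](C(C)C)(C(C)C)C(C)C)c(C)c(OC)c1O[Si](C(C)C)(C(C)C)C(C)C)[C@H](CC=C(C)C)O | intermediate
18 | (S)-2-[3-methoxy-4-methyl-2,5-bis(triisopropylsilyloxy)phenyl]-6-methylhepta-1,5-dien-3-yl (Z)-2-methylbut-2-enoate | C=C(c1cc(O[Si](C(C)C)(C(C)C)C(C)C)c(C)c(OC)c1O[Si](C(C)C)(C(C)C)C(C)C)[C@H](CC=C(C)C)OC(=O)/C(C)=C\C | intermediate
19 | (S)-2-(2,5-dihydroxy-3-methoxy-4-methylphenyl)-6-methylhepta-1,5-dien-3-yl (Z)-2-methylbut-2-enoate | C=C(c1cc(O)c(C)c(OC)c1O)[C@H](CC=C(C)C)OC(=O)/C(C)=C\C | intermediate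
20 | (S)-2-(5-acetoxy-2-hydroxy-3-methoxy-4-methylphenyl)-6-methylhepta-1,5-dien-3-yl (Z)-2-methylbut-2-enoate | C=C(c1cc(OC(C)=O)c(C)c(OC)c1O)[C@H](CC=C(C)C)OC(=O)/C(C)=C\C | target

Total step count: 11. Longest linear sequence: 10 steps (steps 1–6, then 8–11; step 7 is the side branch).

Steps most likely to fail

Step 8. Ate-complex formation or the 1,2-migration may be sluggish at the hindered boron centre, allylic deprotonation of 13 may compete, and enantiopurity may erode. The fallback sets out from vinyl triflate 10 and alcohol 12. Alcohol 12 is oxidised with Dess–Martin periodinane (NaHCO3, CH2Cl2, 0 °C) to 4-methylpent-3-enal F1, which is used at once. F1 is coupled with 10 in a catalytic asymmetric Nozaki–Hiyama–Kishi reaction (CrCl2 with a chiral oxazoline–sulfonamide ligand, NiCl2·neocuproine, Mn, Cp2ZrCl2, LiCl, MeCN, rt), the ligand enantiomer being chosen to deliver the (S) alcohol. This should give 17 directly, where the route is rejoined. It is held in reserve because it relies on a labile β,γ-unsaturated aldehyde and on catalyst-controlled facial selectivity that is less predictable for this hindered alkenyl partner.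

Step 11. Site selectivity between the two phenolic hydroxyls may be poor, over-acetylation may occur, and the free hydroquinone may oxidise in air. The fallback sets out from bis-silyl ether 18 and moves the selectivity to the desilylation. One equivalent of TBAF in THF at −40 °C in the presence of Ac2O should cleave only the less hindered C5' silyl ether and trap the phenoxide as its acetate, giving (S)-2-[5-acetoxy-3-methoxy-4-methyl-2-(triisopropylsilyloxy)phenyl]-6-methylhepta-1,5-dien-3-yl (Z)-2-methylbut-2-enoate F2. HF·pyridine (THF/pyridine, 0 °C → rt) then removes the remaining hindered silyl group and arrives at 20, so the free hydroquinone 19 is never formed.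

Step 3. Conversion may be low, over-oxidation to quinoid material may occur, and the water-soluble sulfate may be hard to isolate. The fallback sets out from phenol 6. Bromination with NBS (MeCN, 0 °C), directed para to the hydroxyl, should give 1-(5-bromo-2-hydroxy-3-methoxy-4-methylphenyl)ethanone F3. Palladium-catalysed hydroxylation (Pd2(dba)3, tBuXPhos, KOH, dioxane/H2O, 100 °C; acidic work-up) then converts C–Br into C–OH and returns to hydroquinone 8.

Further compounds
F1 | step 8 | 4-methylpent-3-enal | CC(C)=CCC=O
F2 | step 11 | (S)-2-[5-acetoxy-3-methoxy-4-methyl-2-(triisopropylsilyloxy)phenyl]-6-methylhepta-1,5-dien-3-yl (Z)-2-methylbut-2-enoate | C=C(c1cc(OC(C)=O)c(C)c(OC)c1O[Si](C(C)C)(C(C)C)C(C)C)[C@H](CC=C(C)C)OC(=O)/C(C)=C\C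
F3 | step 3 | 1-(5-bromo-2-hydroxy-3-methoxy-4-methylphenyl)ethanone | CC(=O)c1cc(Br)c(C)c(OC)c1O
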